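**Retrosynthetic overview**

1. Target ⇐ reduction of the side-chain ester of a C50 ester; C7=C8 ⇐ Wittig reaction of an ε-ring C15 phosphonium salt with a C35 polyene aldehyde.
2. C35 aldehyde ⇐ Wittig reaction (C7'=C8') of crocetindialdehyde with the acyclic C15 dienyl phosphonium salt.
3. The only ring ⇐ proton-initiated cation–olefin cyclisation of an acyclic allylic phosphonium salt carrying the 1,16-ene (protonation at C16, C1–C6 bond, loss of H-4), as in the ε-cyclase step of C50 carotenoid biosynthesis; the ring closure itself delivers the Wittig salt and sets C6 from C2.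
4. Cyclisation precursor ⇐ (3R)-6-oxo-3-(prop-1-en-2-yl)heptanal ⇐ (R)-limonene oxide (C2 from the chiral pool).
5. Acyclic end ⇐ enone ⇐ ring cleavage of (R)-α-terpineol (C2' from the chiral pool, C1'–OH already in place).

Assumption: (+)-limonene oxide (from (R)-limonene, cis/trans mixture), (R)-(+)-α-terpineol of ≥98% ee and all-E crocetindialdehyde are bought as catalogue compounds; positions are given with carotenoid locants (ring half C1–C20, acyclic half primed).

**Route**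

Step 1
Reactants: 1 (+)-limonene oxide [(4R)-limonene 1,2-epoxide]
Product: 3 (3R)-6-oxo-3-(prop-1-en-2-yl)heptanal, via limonene-1,2-diol 2 (not isolated)
Conditions: H5IO6 (1.2 equiv), THF/H2O 4:1, 0 °C → rt
Reagents that add atoms: water, O
Why: Acid-promoted epoxide hydrolysis followed by periodate glycol cleavage (Malaprade) opens the ring between the two oxygenated carbons without touching the isopropenyl group, and the stereocentre (later C2) comes unchanged from (R)-limonene.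

Step 2
Reactants: 3 (3R)-6-oxo-3-(prop-1-en-2-yl)heptanal
Product: 4 ethyl (2E,5R)-2-methyl-8-oxo-5-(prop-1-en-2-yl)non-2-enoate
Conditions: Ph3P=C(Me)CO2Et (1.1 equiv), CH2Cl2, rt
Reagents that add atoms: ethyl 2-(triphenylphosphoranylidene)propanoate, CCOC(=O)C(C)=P(c1ccccc1)(c1ccccc1)c1ccccc1
Why: Wittig olefination with a stabilised ylide reacts only with the aldehyde, not the methyl ketone, and gives the E-configured 2-methyl enoate of the C5 side chain.

Step 3
Reactants: 4 ethyl (2E,5R)-2-methyl-8-oxo-5-(prop-1-en-2-yl)non-2-enoate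
Product: 5 ethyl (2E,5R)-8-hydroxy-2,8-dimethyl-5-(prop-1-en-2-yl)deca-2,9-dienoate (1:1 epimers at C8)
Conditions: CH2=CHMgBr (1.2 equiv), THF, −78 °C; aq NH4Cl
Reagents that add atoms: vinylmagnesium bromide, C=C[Mg]Br
Why: Grignard 1,2-addition is much faster at the methyl ketone than at the α-methyl enoate at −78 °C, and the new carbinol centre (1:1) is erased in the next step.

Step 4
Reactants: 5 ethyl (2E,5R)-8-hydroxy-2,8-dimethyl-5-(prop-1-en-2-yl)deca-2,9-dienoate
Product: 6 [(2E,6R,8E)-10-ethoxy-3,9-dimethyl-10-oxo-6-(prop-1-en-2-yl)deca-2,8-dien-1-yl]triphenylphosphonium triflate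
Conditions: PPh3 (1.05 equiv), TfOH (1.0 equiv, premixed), CH2Cl2, 0 °C → rt; recrystallisation of the E salt
Reagents that add atoms: triphenylphosphine, c1ccc(cc1)P(c1ccccc1)c1ccccc1; trifluoromethanesulfonic acid, OS(=O)(=O)C(F)(F)F
Why: SN1 allylic substitution with 1,3-transposition, the standard way from a vinyl carbinol to a carotenoid Wittig salt, puts phosphorus on the primary end of the allyl cation; the expected E:Z ratio is about 3:1 and the E salt is taken on after recrystallisation.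

Step 5
Reactants: 6 [(2E,6R,8E)-10-ethoxy-3,9-dimethyl-10-oxo-6-(prop-1-en-2-yl)deca-2,8-dien-1-yl]triphenylphosphonium triflate
Product: 7 ({(1R,5R)-5-[(2E)-4-ethoxy-3-methyl-4-oxobut-2-en-1-yl]-2,6,6-trimethylcyclohex-2-en-1-yl}methyl)triphenylphosphonium triflate
Conditions: TfOH (4 equiv), CH2Cl2/2-nitropropane 1:1, −78 → −30 °C; aq NaHCO3
Reagents that add atoms: none
Why: Proposed new method: triflic acid protonates the remote 1,1-disubstituted alkene at C16 (the C5=C6 alkene is shielded from protonation by the neighbouring phosphonium charge and the enoate is inert), the tertiary C1 cation is captured by the E-configured C5=C6 alkene through a chair transition state with the C2 side chain and the CH2PPh3 group both equatorial, which sets C6 cis to C2 (2R,6R), and loss of H-4 gives the ε-type ring alkene; the closest known reactions are the Brønsted-acid cation–olefin cyclisations of geranyl sulfones, geranyl acetate and geranylammonium salts to α-cyclogeranyl compounds and of pseudoirone to cis-α-irone.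

Step 6
Reactants: 8 (R)-(+)-α-terpineol
Product: 11 4-[(3R)-5-hydroxy-2,2-dimethyloxolan-3-yl]butan-2-one (lactol), via p-menthane-1,2,8-triol 9 (not isolated), via open-chain hydroxy keto aldehyde 10 (not isolated)
Conditions: OsO4 (2 mol%), NaIO4 (4 equiv), 2,6-lutidine (2 equiv), dioxane/H2O 3:1, rt
Reagents that add atoms: sodium periodate, [Na+].[O-]I(=O)(=O)=O
Why: Lemieux–Johnson oxidation (catalytic dihydroxylation, then periodate glycol cleavage) opens the ring at its only alkene and the tertiary hydroxyl closes onto the aldehyde as a lactol; the stereocentre (later C2') comes unchanged from (R)-α-terpineol.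

Step 7
Reactants: 11 4-[(3R)-5-hydroxy-2,2-dimethyloxolan-3-yl]butan-2-one
Product: 12 (5R)-5-(2-hydroxypropan-2-yl)-8-methylnon-7-en-2-one
Conditions: i-PrPPh3I (3 equiv), n-BuLi (2.9 equiv), THF, 0 °C; then 11, −78 °C → rt
Reagents that add atoms: isopropyltriphenylphosphonium iodide (as its ylide), CC(C)[P+](c1ccccc1)(c1ccccc1)c1ccccc1.[I-]
Why: Wittig olefination of the lactol through its open hydroxy-aldehyde form installs the 3-methylbut-2-enyl group (no E/Z question), the hindered disubstituted ylide reacting with the aldehyde far faster than with the methyl ketone.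

Step 8
Reactants: 12 (5R)-5-(2-hydroxypropan-2-yl)-8-methylnon-7-en-2-one
Product: 13 (3E,5S)-5-(2-hydroxypropan-2-yl)-8-methylnona-3,7-dien-2-one
Conditions: IBX (2.5 equiv), DMSO, 70 °C
Reagents that add atoms: none
Why: IBX dehydrogenation of a ketone (Nicolaou) can only take place on the CH2CH2 side of the methyl ketone and gives the E-enone, creating the 3',4'-double bond without touching the stereocentre (the descriptor changes from R to S only because the priorities change).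

Step 9
Reactants: 13 (3E,5S)-5-(2-hydroxypropan-2-yl)-8-methylnona-3,7-dien-2-one
Product: 14 (4E,6S)-6-(2-hydroxypropan-2-yl)-3,9-dimethyldeca-1,4,8-trien-3-ol (1:1 epimers at C3)
Conditions: CH2=CHMgBr (2.5 equiv), THF, −78 → −20 °C; aq NH4Cl
Reagents that add atoms: vinylmagnesium bromide, C=C[Mg]Br
Why: Grignard 1,2-addition to the methyl enone (as with the ionones) after the first equivalent has deprotonated the tertiary hydroxyl; the new carbinol centre (1:1) is erased in the next step.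

Step 10
Reactants: 14 (4E,6S)-6-(2-hydroxypropan-2-yl)-3,9-dimethyldeca-1,4,8-trien-3-ol
Product: 15 [(2E,4E,6S)-6-(2-hydroxypropan-2-yl)-3,9-dimethyldeca-2,4,8-trien-1-yl]triphenylphosphonium bromide
Conditions: PPh3·HBr (1.05 equiv), MeOH/CH2Cl2, 0 °C → rt; recrystallisation
Reagents that add atoms: triphenylphosphine hydrobromide, [Br-].[PH+](c1ccccc1)(c1ccccc1)c1ccccc1
Why: SN1 allylic substitution with transposition through the pentadienyl cation, which PPh3 captures at the unhindered primary end to give the conjugated (2E,4E)-dienyl Wittig salt; the saturated tertiary alcohol and C6 are not involved.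

Step 11
Reactants: 15 [(2E,4E,6S)-6-(2-hydroxypropan-2-yl)-3,9-dimethyldeca-2,4,8-trien-1-yl]triphenylphosphonium bromide; 16 crocetindialdehyde
Product: 19 (2E,4E,6E,8E,10E,12E,14E,16E,18E,20E,22S)-22-(2-hydroxypropan-2-yl)-2,6,11,15,19,25-hexamethylhexacosa-2,4,6,8,10,12,14,16,18,20,24-undecaenal (C35 hydroxy aldehyde; CHO = C8), via dienyl ylide 17 (not isolated), via 7'Z-isomer 18 (not isolated)
Conditions: 16 (3 equiv), NaOMe (1.1 equiv), CH2Cl2/MeOH, 0 °C → rt; then EtOAc, reflux, 2 h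
Reagents that add atoms: none
Why: Wittig reaction of the semi-stabilised dienyl ylide with one formyl group of the dialdehyde used in excess, followed by thermal Z→E isomerisation of the sterically hindered new 7',8'-cis bond, the standard carotenoid chain assembly.

Step 12
Reactants: 7 ({(1R,5R)-5-[(2E)-4-ethoxy-3-methyl-4-oxobut-2-en-1-yl]-2,6,6-trimethylcyclohex-2-en-1-yl}methyl)triphenylphosphonium triflate; 19 C35 hydroxy aldehyde
Product: 22 (all-E,2R,6R,2'S)-2-[(2E)-3-(ethoxycarbonyl)but-2-en-1-yl]-2'-(3-methylbut-2-en-1-yl)-3',4'-didehydro-1',2'-dihydro-ε,ψ-caroten-1'-ol (C50 ethyl ester), via ring-end ylide 20 (not isolated), via 7Z-isomer 21 (not isolated)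
Conditions: 7 (1.3 equiv), NaN(SiMe3)2 (1.25 equiv), THF, −78 °C; then 19, −78 °C → rt; then heptane, reflux, 3 h
Reagents that add atoms: none
Why: Wittig reaction of the non-stabilised C7 ylide with the C8 aldehyde forms the 7,8-bond mainly Z, and this hindered cis bond is isomerised thermally to E; C6 next to the ylide carbon has no acidic hydrogen and keeps its configuration.

Step 13
Reactants: 22 C50 ethyl ester
Product: 23 (all-E,2R,6R,2'S)-2-[(2E)-4-hydroxy-3-methylbut-2-en-1-yl]-2'-(3-methylbut-2-en-1-yl)-3',4'-didehydro-1',2'-dihydro-ε,ψ-caroten-1'-ol (CNP0409952.1)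
Conditions: i-Bu2AlH (4 equiv), CH2Cl2, −78 °C
Reagents that add atoms: none
Why: DIBAL-H 1,2-reduction of the conjugated ester gives the primary allylic alcohol at −78 °C and leaves the polyene, the ring alkene and the tertiary alcohol untouched.

**Compound list**

1 | (+)-limonene oxide, (4R)-1-methyl-4-(prop-1-en-2-yl)-7-oxabicyclo[4.1.0]heptane (cis/trans mixture at the epoxide) | CC(=C)[C@@H]1CCC2(C)OC2C1 | starting material
2 | (1S,2S,4R)-1-methyl-4-(prop-1-en-2-yl)cyclohexane-1,2-diol (limonene-1,2-diol) | C[C@]1(O)CC[C@H](C[C@@H]1O)C(C)=C | intermediate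
3 | (3R)-6-oxo-3-(prop-1-en-2-yl)heptanal | O=CC[C@@H](CCC(C)=O)C(C)=C | intermediate
4 | ethyl (2E,5R)-2-methyl-8-oxo-5-(prop-1-en-2-yl)non-2-enoate | CCOC(=O)/C(C)=C/C[C@@H](CCC(C)=O)C(C)=C | intermediate
5 | ethyl (2E,5R)-8-hydroxy-2,8-dimethyl-5-(prop-1-en-2-yl)deca-2,9-dienoate (1:1 at C8) | CCOC(=O)/C(C)=C/C[C@@H](CCC(C)(O)C=C)C(C)=C | intermediate
6 | [(2E,6R,8E)-10-ethoxy-3,9-dimethyl-10-oxo-6-(prop-1-en-2-yl)deca-2,8-dien-1-yl]triphenylphosphonium triflate | CCOC(=O)/C(C)=C/C[C@@H](CC/C(C)=C/C[P+](c1ccccc1)(c1ccccc1)c1ccccc1)C(C)=C.[O-]S(=O)(=O)C(F)(F)F | intermediate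
7 | ({(1R,5R)-5-[(2E)-4-ethoxy-3-methyl-4-oxobut-2-en-1-yl]-2,6,6-trimethylcyclohex-2-en-1-yl}methyl)triphenylphosphonium triflate (ε-ring Wittig salt; carotenoid C2 and C6 both R, cis) | [O-]S(=O)(=O)C(F)(F)F.c1ccc(cc1)[P+](c1ccccc1)(c1ccccc1)C[C@@H]1C(C)=CC[C@H](C/C=C(\C)C(=O)OCC)C1(C)C | intermediate
8 | (R)-(+)-α-terpineol, 2-[(1R)-4-methylcyclohex-3-en-1-yl]propan-2-ol | CC1=CC[C@@H](CC1)C(C)(C)O | starting material
9 | (4R)-4-(2-hydroxypropan-2-yl)-1-methylcyclohexane-1,2-diol (p-menthane-1,2,8-triol; cis-1,2-diol from either face) | CC1(O)CC[C@H](CC1O)C(C)(C)O | intermediate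
10 | (3R)-3-(2-hydroxypropan-2-yl)-6-oxoheptanal | O=CC[C@@H](CCC(C)=O)C(C)(C)O | intermediate
11 | 4-[(3R)-5-hydroxy-2,2-dimethyloxolan-3-yl]butan-2-one (lactol, anomer mixture) | CC(=O)CC[C@@H]1CC(O)OC1(C)C | intermediate
12 | (5R)-5-(2-hydroxypropan-2-yl)-8-methylnon-7-en-2-one | CC(C)=CC[C@@H](CCC(C)=O)C(C)(C)O | intermediate
13 | (3E,5S)-5-(2-hydroxypropan-2-yl)-8-methylnona-3,7-dien-2-one | CC(C)=CC[C@@H](/C=C/C(C)=O)C(C)(C)O | intermediate
14 | (4E,6S)-6-(2-hydroxypropan-2-yl)-3,9-dimethyldeca-1,4,8-trien-3-ol (1:1 at C3) | CC(C)=CC[C@@H](/C=C/C(C)(O)C=C)C(C)(C)O | intermediate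
15 | [(2E,4E,6S)-6-(2-hydroxypropan-2-yl)-3,9-dimethyldeca-2,4,8-trien-1-yl]triphenylphosphonium bromide | CC(C)=CC[C@@H](/C=C/C(C)=C/C[P+](c1ccccc1)(c1ccccc1)c1ccccc1)C(C)(C)O.[Br-] | intermediate
16 | crocetindialdehyde, (2E,4E,6E,8E,10E,12E,14E)-2,6,11,15-tetramethylhexadeca-2,4,6,8,10,12,14-heptaenedial | O=C/C(C)=C/C=C/C(C)=C/C=C/C=C(C)/C=C/C=C(C)/C=O | starting material
17 | [(2E,4E,6S)-6-(2-hydroxypropan-2-yl)-3,9-dimethyldeca-2,4,8-trien-1-ylidene]triphenylphosphorane (ylide of 15) | CC(C)=CC[C@@H](/C=C/C(C)=C/C=P(c1ccccc1)(c1ccccc1)c1ccccc1)C(C)(C)O | intermediate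
18 | 7'Z-isomer of 19 (16Z in the hexacosa numbering) | CC(C)=CC[C@@H](/C=C/C(C)=C/C=C\C(C)=C\C=C\C(C)=C\C=C\C=C(C)\C=C\C=C(C)\C=O)C(C)(C)O | intermediate
19 | (2E,4E,6E,8E,10E,12E,14E,16E,18E,20E,22S)-22-(2-hydroxypropan-2-yl)-2,6,11,15,19,25-hexamethylhexacosa-2,4,6,8,10,12,14,16,18,20,24-undecaenal (C35 hydroxy aldehyde, C8 to C1' of the target) | CC(C)=CC[C@@H](/C=C/C(C)=C/C=C/C(C)=C/C=C/C(C)=C/C=C/C=C(C)/C=C/C=C(C)/C=O)C(C)(C)O | intermediate
20 | ethyl (2E)-2-methyl-4-{(1R,5R)-4,6,6-trimethyl-5-[(triphenyl-λ5-phosphanylidene)methyl]cyclohex-3-en-1-yl}but-2-enoate (ylide of 7) | c1ccc(cc1)P(c1ccccc1)(c1ccccc1)=C[C@@H]1C(C)=CC[C@H](C/C=C(\C)C(=O)OCC)C1(C)C | intermediate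
21 | 7Z-isomer of 22 | CC(C)=CC[C@@H](/C=C/C(C)=C/C=C/C(C)=C/C=C/C(C)=C/C=C/C=C(C)/C=C/C=C(C)/C=C\[C@@H]1C(C)=CC[C@H](C/C=C(\C)C(=O)OCC)C1(C)C)C(C)(C)O | intermediate
22 | (all-E,2R,6R,2'S)-2-[(2E)-3-(ethoxycarbonyl)but-2-en-1-yl]-2'-(3-methylbut-2-en-1-yl)-3',4'-didehydro-1',2'-dihydro-ε,ψ-caroten-1'-ol | CC(C)=CC[C@@H](/C=C/C(C)=C/C=C/C(C)=C/C=C/C(C)=C/C=C/C=C(C)/C=C/C=C(C)/C=C/[C@@H]1C(C)=CC[C@H](C/C=C(\C)C(=O)OCC)C1(C)C)C(C)(C)O | intermediate
23 | (all-E,2R,6R,2'S)-2-[(2E)-4-hydroxy-3-methylbut-2-en-1-yl]-2'-(3-methylbut-2-en-1-yl)-3',4'-didehydro-1',2'-dihydro-ε,ψ-caroten-1'-ol | CC(C)=CC[C@@H](/C=C/C(C)=C/C=C/C(C)=C/C=C/C(C)=C/C=C/C=C(C)/C=C/C=C(C)/C=C/[C@@H]1C(C)=CC[C@H](C/C=C(\C)CO)C1(C)C)C(C)(C)O | target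

**Step count**

Total: 13 steps. Longest linear sequence: 8 steps (8 → 23 through steps 6–13); the ring branch 1 → 7 is 5 steps and joins at step 12.

**Steps most likely to fail, with fallbacks**

Step 5 (ring closure on the phosphonium salt). The phosphonium charge lowers the nucleophilicity of the C5=C6 alkene. The C1 cation can then leak by 1,2-hydride shift or elimination towards C2, which would erode the C2 configuration, and the product can drift to the exocyclic or the C5=C6 alkene isomer. Fallback, setting out from 5 and coming back at 22: the ring is closed on a neutral sulfone (the precedented geranyl sulfone cyclisation) and the 7,8-bond is made by Julia–Kocienski olefination instead of a Wittig reaction. 1-Phenyl-1H-tetrazole-5-thiol with catalytic TfOH in CH2Cl2 converts 5 with allylic transposition into ethyl (2E,5R,8E)-2,8-dimethyl-10-[(1-phenyl-1H-tetrazol-5-yl)sulfanyl]-5-(prop-1-en-2-yl)deca-2,8-dienoate F1. (NH4)6Mo7O24/H2O2 in EtOH oxidises sulfur only and gives ethyl (2E,5R,8E)-2,8-dimethyl-10-[(1-phenyl-1H-tetrazol-5-yl)sulfonyl]-5-(prop-1-en-2-yl)deca-2,8-dienoate F2, whose E isomer is separated on silica. TfOH in CH2Cl2 at −78 → −30 °C cyclises it to ethyl (2E)-2-methyl-4-[(1R,5R)-4,6,6-trimethyl-5-{[(1-phenyl-1H-tetrazol-5-yl)sulfonyl]methyl}cyclohex-3-en-1-yl]but-2-enoate F3. Deprotonation with KN(SiMe3)2 in THF at −78 °C and addition of 19 gives 22 directly and E-selectively.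

Step 4 (E geometry of the allylic salt). The allylic transposition gives only about 3:1 E:Z. The Z salt would cyclise mainly to the 2,6-trans ring, so the diastereomeric purity of 7 depends on how well the E salt can be recrystallised. Fallback, setting out from 3 and coming back at 6: the E alkene is built by olefination and the isomers are separated as neutral esters. The aldehyde of 3 is masked selectively (HC(OMe)3, MeOH, cat. p-TsOH, 0 °C) as (5R)-7,7-dimethoxy-5-(prop-1-en-2-yl)heptan-2-one F4. Horner–Wadsworth–Emmons reaction of the ketone ((EtO)2P(O)CH2CO2Et, NaH, THF; E:Z about 4:1, chromatography) gives ethyl (2E,6R)-8,8-dimethoxy-3-methyl-6-(prop-1-en-2-yl)oct-2-enoate F5. i-Bu2AlH gives (2E,6R)-8,8-dimethoxy-3-methyl-6-(prop-1-en-2-yl)oct-2-en-1-ol F6, and aqueous oxalic acid in THF frees (3R,6E)-8-hydroxy-6-methyl-3-(prop-1-en-2-yl)oct-6-enal F7. The Wittig reagent of step 2 converts it into ethyl (2E,5R,8E)-10-hydroxy-2,8-dimethyl-5-(prop-1-en-2-yl)deca-2,8-dienoate F8, and PPh3/TfOH in CH2Cl2 turns the primary allylic alcohol into 6 with the E geometry kept.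

Step 8 (dehydrogenation with IBX). Conversion of an unactivated acyclic ketone can be low, and the hot, slightly acidic medium may over-oxidise the enone to a dienone or epimerise the γ-stereocentre through the dienol. Fallback, setting out from 12 and coming back at 13: enolisation and oxidation are separated (Saegusa–Ito oxidation). Me3SiCl/NaI/Et3N in MeCN (thermodynamic enolisation; the tertiary alcohol is silylated as well) gives (2Z,5S)-8-methyl-2-(trimethylsilyloxy)-5-[2-(trimethylsilyloxy)propan-2-yl]nona-2,7-diene F9. Pd(OAc)2 in MeCN at rt gives (3E,5S)-8-methyl-5-[2-(trimethylsilyloxy)propan-2-yl]nona-3,7-dien-2-one F10, and K2CO3 in MeOH removes the silyl ether to give 13.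

**Further compounds**

F1 | step 5 | ethyl (2E,5R,8E)-2,8-dimethyl-10-[(1-phenyl-1H-tetrazol-5-yl)sulfanyl]-5-(prop-1-en-2-yl)deca-2,8-dienoate | CCOC(=O)/C(C)=C/C[C@@H](CC/C(C)=C/CSc1nnnn1-c1ccccc1)C(C)=C
F2 | step 5 | ethyl (2E,5R,8E)-2,8-dimethyl-10-[(1-phenyl-1H-tetrazol-5-yl)sulfonyl]-5-(prop-1-en-2-yl)deca-2,8-dienoate | CCOC(=O)/C(C)=C/C[C@@H](CC/C(C)=C/CS(=O)(=O)c1nnnn1-c1ccccc1)C(C)=C
F3 | step 5 | ethyl (2E)-2-methyl-4-[(1R,5R)-4,6,6-trimethyl-5-{[(1-phenyl-1H-tetrazol-5-yl)sulfonyl]methyl}cyclohex-3-en-1-yl]but-2-enoate | O=S(=O)(C[C@@H]1C(C)=CC[C@H](C/C=C(\C)C(=O)OCC)C1(C)C)c1nnnn1-c1ccccc1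
F4 | step 4 | (5R)-7,7-dimethoxy-5-(prop-1-en-2-yl)heptan-2-one | COC(OC)C[C@@H](CCC(C)=O)C(C)=C
F5 | step 4 | ethyl (2E,6R)-8,8-dimethoxy-3-methyl-6-(prop-1-en-2-yl)oct-2-enoate | COC(OC)C[C@@H](CC/C(C)=C/C(=O)OCC)C(C)=C
F6 | step 4 | (2E,6R)-8,8-dimethoxy-3-methyl-6-(prop-1-en-2-yl)oct-2-en-1-ol | COC(OC)C[C@@H](CC/C(C)=C/CO)C(C)=C
F7 | step 4 | (3R,6E)-8-hydroxy-6-methyl-3-(prop-1-en-2-yl)oct-6-enal | O=CC[C@@H](CC/C(C)=C/CO)C(C)=C
F8 | step 4 | ethyl (2E,5R,8E)-10-hydroxy-2,8-dimethyl-5-(prop-1-en-2-yl)deca-2,8-dienoate | CCOC(=O)/C(C)=C/C[C@@H](CC/C(C)=C/CO)C(C)=C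
F9 | step 8 | (2Z,5S)-8-methyl-2-(trimethylsilyloxy)-5-[2-(trimethylsilyloxy)propan-2-yl]nona-2,7-diene | CC(C)=CC[C@@H](C/C=C(/C)O[Si](C)(C)C)C(C)(C)O[Si](C)(C)C
F10 | step 8 | (3E,5S)-8-methyl-5-[2-(trimethylsilyloxy)propan-2-yl]nona-3,7-dien-2-one | CC(C)=CC[C@@H](/C=C/C(C)=O)C(C)(C)O[Si](C)(C)C
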